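(The rate constants were drawn at random within sensible limits.)

The constants below are those at 0 °C; the flasks share one charge and one time but stand at different temperatures.

    partner + free catalyst → catalyst intermediate A (k1 = 3.4 /M/s, Ea1 = 43.0 kJ/mol)
    substrate + catalyst intermediate A ⇌ catalyst intermediate B (K2 = 3.2 /M, k2 = 810 /M/s, Ea2 = 39.0 kJ/mol, ΔH2 = −13.0 kJ/mol)
    catalyst intermediate B → free catalyst + target (k3 = 12 /s, Ea3 = 59.0 kJ/mol)
    substrate + free catalyst → spent catalyst (k4 = 0.0014 /M/s, Ea4 = 45.0 kJ/mol)
    partner ⇌ dormant form (K5 = 3.9, k5 = 0.054 /s, Ea5 = 68.0 kJ/mol, ΔH5 = −8.00 kJ/mol)
    (constants at 0 °C)

| setting | midnight | dusk | spring |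
|---|---|---|---|
| substrate | 1.5 M | 1.5 M | 1.5 M |
| partner | 1.58 M | 1.58 M | 1.58 M |
| free catalyst | 15 mM | 15 mM | 15 mM |
| temperature | −15 °C | 15 °C | 0 °C |
| time | 12 s | 12 s | 12 s |

- the flask with the highest amount of target, in percent of the substrate charged ("all alike" if they lie within 1.5 percentage points) (midnight / dusk / spring / all alike)
- final target, as a percentage of the substrate charged, in midnight
- final target, as a percentage of the substrate charged, in dusk
- final target, as a percentage of the substrate charged, in spring

- constants are those at 0 °C; use the activation energies and enthalpies for any other temperature

Catalyst goes round: free catalyst takes up partner to give intermediate A, substrate turns that into intermediate B, and B releases target and free catalyst. Which constants must be good shows first in midnight, the coldest flask. The capture constant of substrate can be rough. In midnight capture runs at 448 /s and its reverse at 66.9 /s, against a release of 2.65 /s, so intermediates A and B stand in equilibrium and capture drops out of the round. The binding constant, 4.46 /M here, stretches the release time by the factor 1.15, so an error in it is diluted. Loss to spent catalyst in midnight can be rough too, at 6.64 × 10⁻⁴ /s against entry of partner at 1.79 /s. Entry and release must be good, as each is one leg of the round. How good the forward dormancy constant must be differs from flask to flask: its product with the time is 0.114 in midnight, 0.648 in spring and 3.08 in dusk.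

Now the number. Waiting for partner at its charge takes 0.559 s in midnight, and release takes 0.433 s. Their sum is the turn time τ, the mean time of one round of one catalyst: 0.993 s. Catalyst charged times the time, divided by τ, gives the target at full partner, a ceiling of 12.1% of the substrate in midnight. The same sum gives 0.287 s and a ceiling of 41.8% in spring. In dusk it gives 0.0971 s and 124%, more than the substrate charged. So in spring and dusk this reckoning ends at ceilings, and the partner has to be watched.

The forecast names dusk as highest, with 11% in midnight, 40% in dusk and 29% in spring, holding that dormancy “drains most of the partner within a few seconds” at 15 °C. All its figures lie below these ceilings.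

The simulation gives dusk as highest, with 11.0% in midnight, 42.1% in dusk and 28.9% in spring, as the forecast said within its tolerance. Partner left at the end is 79%, 11% and 36% of its charge in the same order.

Read backwards, midnight's yield gives a mean turn time of 1.09 s, over a run that ends with 79% of the partner. The catalyst charge does not enter τ, so the neighbour of midnight with 0.0090 M of free catalyst keeps 0.993 s and is reckoned at 7.25% of the substrate. That neighbour ends at 6.70%, a turn time of 1.07 s, with 83% of its partner left.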